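**Retrosynthetic overview**
1. C2'–O disconnection (key): the 2'-oxygen of ring B is put on bromo acid 1 by a carboxylate-directed C–H lactonization to benzofuranone 2. This is the first ring formed, and it places the oxygen para to the bromine.
2. Lactone 2 only carries that oxygen: it is opened and capped as the isopropyl ether (through 3 and 4) to give acid 5, so that only the ring A phenol can later close the pyranone.
3. Pyranone disconnections: C4–C4a (Friedel–Crafts acylation of resorcinol 6 by 5, ketone 7) and C2 from DMF with O1–C2 closure. Ring C of isoflavone 8 is the second and last ring formed; rings A and B are bought.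
4. Ether cleavage gives bromophenol 9; the C5'–prenyl bond is made last by Stille coupling with stannane 10 to give target 11.

Assumption: the target has no stereocentre and no configurable double bond, so "single enantiomer" is taken to mean the one achiral compound drawn.

**Step 1**
Reactants: 1 2-(3-bromo-4-methoxyphenyl)acetic acid
Product: 2 5-bromo-6-methoxy-1-benzofuran-2(3H)-one
Conditions: Pd(OAc)2 (10 mol %), N-acetylglycine (30 mol %), PhI(OAc)2 (1.5 equiv), KOAc (20 mol %), t-AmOH, 80 °C
Reagents that add atoms: none
Why: Proposed new method: carboxylate-directed ortho C–H lactonization of an arylacetic acid that has no α-substituents; the carboxylate binds divalent palladium and amino-acid-assisted concerted metalation–deprotonation gives the six-membered palladacycle at the less hindered C6–H (para to Br; the other ortho C–H is flanked by Br), PhI(OAc)2 oxidises it to tetravalent palladium, and C(aryl)–O reductive elimination closes the lactone, while the aryl bromide survives because no zerovalent palladium is formed and the weakly basic alcohol medium limits enolisation and over-oxidation of the product; closest known reaction type: palladium-catalysed C–H lactonization of α,α-disubstituted arylacetic acids to benzofuranones, together with the ortho C–H iodination and olefination of parent phenylacetic acids through the same palladacycle.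

**Step 2**
Reactants: 2 5-bromo-6-methoxy-1-benzofuran-2(3H)-one
Product: 5 2-[5-bromo-4-methoxy-2-(propan-2-yloxy)phenyl]acetic acid, via dipotassium phenoxide carboxylate 3 (not isolated), via isopropyl ester ether 4 (not isolated)
Conditions: KOH (2.2 equiv), DMSO/H2O, 25 °C; i-PrI (3 equiv), 50 °C; then aq KOH, 60 °C; then HCl
Reagents that add atoms: 2-iodopropane CC(C)I; potassium hydroxide [K+].[OH-]
Why: Hydroxide opens the aryl lactone (saponification), both oxygens are alkylated by the secondary iodide (Williamson etherification and carboxylate alkylation), and only the ester is then saponified, which leaves the isopropyl ether that masks the 2'-oxygen.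

**Step 3**
Reactants: 5 2-[5-bromo-4-methoxy-2-(propan-2-yloxy)phenyl]acetic acid; 6 resorcinol (benzene-1,3-diol)
Product: 8 3-[5-bromo-4-methoxy-2-(propan-2-yloxy)phenyl]-7-hydroxy-4H-chromen-4-one, via deoxybenzoin 7 (not isolated)
Conditions: BF3·Et2O (solvent), 85 °C, 90 min; then DMF, MsCl, 70 °C; H2O
Reagents that add atoms: N,N-dimethylformamide CN(C)C=O
Why: Friedel–Crafts (Nencki-type) acylation of resorcinol at C4 gives the boron-chelated deoxybenzoin, which is formylated at the benzylic carbon by the DMF/MsCl Vilsmeier-type reagent and closes through the only free ortho hydroxyl (deoxybenzoin isoflavone synthesis), since the capped 2'-oxygen cannot cyclise to a benzofuran.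

**Step 4**
Reactants: 8 3-[5-bromo-4-methoxy-2-(propan-2-yloxy)phenyl]-7-hydroxy-4H-chromen-4-one
Product: 9 3-(5-bromo-2-hydroxy-4-methoxyphenyl)-7-hydroxy-4H-chromen-4-one
Conditions: BCl3 (4 equiv), CH2Cl2, −78 to 0 °C; then MeOH, H2O
Reagents that add atoms: none
Why: Lewis acid ether dealkylation: BCl3 cleaves the secondary isopropyl aryl ether far faster than the unchelated 4'-methyl ether, and the aryl bromide and chromone are inert at 0 °C.

**Step 5**
Reactants: 9 3-(5-bromo-2-hydroxy-4-methoxyphenyl)-7-hydroxy-4H-chromen-4-one; 10 tributyl(3-methylbut-2-en-1-yl)stannane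
Product: 11 7-hydroxy-3-[2-hydroxy-4-methoxy-5-(3-methylbut-2-en-1-yl)phenyl]-4H-chromen-4-one
Conditions: Pd(PPh3)4 (5 mol %), DMF, 95 °C
Reagents that add atoms: none
Why: Stille coupling: oxidative addition of the aryl bromide to zerovalent palladium, allyl transfer from tin and reductive elimination at the less substituted allyl terminus give the linear prenyl arene under neutral conditions that tolerate both free phenols.

**Compound list**
1 | 2-(3-bromo-4-methoxyphenyl)acetic acid | COc1ccc(CC(=O)O)cc1Br | starting material
2 | 5-bromo-6-methoxy-1-benzofuran-2(3H)-one | COc1cc2OC(=O)Cc2cc1Br | intermediate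
3 | dipotassium 2-(5-bromo-4-methoxy-2-oxidophenyl)acetate | COc1cc([O-])c(CC(=O)[O-])cc1Br.[K+].[K+] | intermediate
4 | propan-2-yl 2-[5-bromo-4-methoxy-2-(propan-2-yloxy)phenyl]acetate | COc1cc(OC(C)C)c(CC(=O)OC(C)C)cc1Br | intermediate
5 | 2-[5-bromo-4-methoxy-2-(propan-2-yloxy)phenyl]acetic acid | COc1cc(OC(C)C)c(CC(=O)O)cc1Br | intermediate
6 | resorcinol (benzene-1,3-diol) | Oc1cccc(O)c1 | starting material
7 | 2-[5-bromo-4-methoxy-2-(propan-2-yloxy)phenyl]-1-(2,4-dihydroxyphenyl)ethan-1-one | COc1cc(OC(C)C)c(CC(=O)c2ccc(O)cc2O)cc1Br | intermediate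
8 | 3-[5-bromo-4-methoxy-2-(propan-2-yloxy)phenyl]-7-hydroxy-4H-chromen-4-one | COc1cc(OC(C)C)c(-c2coc3cc(O)ccc3c2=O)cc1Br | intermediate
9 | 3-(5-bromo-2-hydroxy-4-methoxyphenyl)-7-hydroxy-4H-chromen-4-one | COc1cc(O)c(-c2coc3cc(O)ccc3c2=O)cc1Br | intermediate
10 | tributyl(3-methylbut-2-en-1-yl)stannane | CCCC[Sn](CCCC)(CCCC)CC=C(C)C | starting material
11 | 7-hydroxy-3-[2-hydroxy-4-methoxy-5-(3-methylbut-2-en-1-yl)phenyl]-4H-chromen-4-one | COc1cc(O)c(-c2coc3cc(O)ccc3c2=O)cc1CC=C(C)C | target

**Step count**
Total steps: 5. Longest linear sequence: 5 (1 → 2 → 5 → 8 → 9 → 11).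

**Steps most likely to fail, with fallbacks**

The proposed new lactonization (step 1) is the most uncertain step. Without the α,α-disubstitution of the known substrates the C–O reductive elimination may be slow, and PhI(OAc)2 may oxidise the benzylic position of 1 or 2 or decarboxylate 1. The fallback uses known chemistry, sets out from 1 and comes back at 2. Acid 1 is ortho-iodinated under the established carboxylate-directed conditions (Pd(OAc)2, PhI(OAc)2, I2, DMF, 60 °C) at the same less hindered position, giving 2-(5-bromo-2-iodo-4-methoxyphenyl)acetic acid F1. Copper-catalysed Ullmann-type hydroxylation of the iodide (CuI, 1,10-phenanthroline, aq NaOH, 80 °C; the iodide next to the carboxylate reacts before the bromide) and acidification with HCl then close the lactone 2.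

The one-pot acylation and ring closure (step 3) is the second risk. Hot BF3·Et2O may remove the isopropyl group, after which the free 2'-hydroxyl would divert the material to benzofurans, and the ortho-alkoxy acid may acylate poorly. The fallback sets out from 5 and comes back at 8, passing through an isolated 7.
- Acid 5 is converted with SOCl2 and then aqueous NH3 to 2-[5-bromo-4-methoxy-2-(propan-2-yloxy)phenyl]acetamide F2.
- F2 is dehydrated with (CF3CO)2O and pyridine to 2-[5-bromo-4-methoxy-2-(propan-2-yloxy)phenyl]acetonitrile F3.
- A Hoesch reaction of F3 with resorcinol 6 (ZnCl2, HCl gas, Et2O, 0 °C) gives 2-[5-bromo-4-methoxy-2-(propan-2-yloxy)phenyl]-1-(2,4-dihydroxyphenyl)ethan-1-iminium chloride F4, which is hydrolysed (H2O, 90 °C) to deoxybenzoin 7.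
- Ketone 7 is closed without Lewis acid with DMF dimethyl acetal (THF, 65 °C) through (E)-2-[5-bromo-4-methoxy-2-(propan-2-yloxy)phenyl]-1-(2,4-dihydroxyphenyl)-3-(dimethylamino)prop-2-en-1-one F5, which cyclises with loss of dimethylamine to 8.

The prenyl Stille coupling (step 5) is the third risk. Coupling at the γ-carbon would give the 1,1-dimethylallyl isomer, and the electron-rich bromide may add slowly to palladium or be reduced. The fallback sets out from 9 and comes back at 11. Stille coupling of 9 with allyltributylstannane (Pd(PPh3)4, DMF, 95 °C), which has no regiochemical ambiguity, gives 7-hydroxy-3-[2-hydroxy-4-methoxy-5-(prop-2-en-1-yl)phenyl]-4H-chromen-4-one F6. Olefin cross-metathesis of F6 with 2-methylbut-2-ene (second-generation Grubbs catalyst, RuCl2(=CHPh)(H2IMes)(PCy3), CH2Cl2, 40 °C) then gives 11.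

**Further compounds**
F1 | step 1 | 2-(5-bromo-2-iodo-4-methoxyphenyl)acetic acid | COc1cc(I)c(CC(=O)O)cc1Br
F2 | step 3 | 2-[5-bromo-4-methoxy-2-(propan-2-yloxy)phenyl]acetamide | COc1cc(OC(C)C)c(CC(N)=O)cc1Br
F3 | step 3 | 2-[5-bromo-4-methoxy-2-(propan-2-yloxy)phenyl]acetonitrile | COc1cc(OC(C)C)c(CC#N)cc1Br
F4 | step 3 | 2-[5-bromo-4-methoxy-2-(propan-2-yloxy)phenyl]-1-(2,4-dihydroxyphenyl)ethan-1-iminium chloride | COc1cc(OC(C)C)c(CC(=[NH2+])c2ccc(O)cc2O)cc1Br.[Cl-]
F5 | step 3 | (E)-2-[5-bromo-4-methoxy-2-(propan-2-yloxy)phenyl]-1-(2,4-dihydroxyphenyl)-3-(dimethylamino)prop-2-en-1-one | CN(C)/C=C(\c1cc(Br)c(OC)cc1OC(C)C)C(=O)c1ccc(O)cc1O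
F6 | step 5 | 7-hydroxy-3-[2-hydroxy-4-methoxy-5-(prop-2-en-1-yl)phenyl]-4H-chromen-4-one | COc1cc(O)c(-c2coc3cc(O)ccc3c2=O)cc1CC=C
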